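**Plan**

- Retrosynthesis: the three O–benzyl bonds and the chelated O5–methyl bond are cut last, then the O8–methyl bond. Ring A is cut at C5–C6, C7–C8 and C8–C8a into a ring C pyranonyl methoxycarbene complex of zerovalent chromium, methoxyacetylene and one CO ligand.
- Enabling feature: ring A carries para oxygens on C5 and C8 with C6–H and C7–OMe between them. A carbene carbon (C5), a terminal alkynyl ether (C6, C7) and CO (C8) assemble exactly this array on the C4a=C8a bond, which is the C3=C2–H bond of a ring C 4-pyranone.
- Further back, the carbene is cut at C–Cr to a pyranone-3-carboxylic acid, and the pyranone at O1–C2 and C5–C6 into a ring B aroyl chloride and a benzyloxy keto ester enaminone.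
- Forward order: ring B enters as an acid chloride, ring C is closed by acylation and cyclisation of the enaminone, ring A is annulated last; O8-methylation and one global dealkylation finish.
- Stereochemistry: the target is achiral, so no stereocentre or defined double bond has to be set.

Key step: step 11

Assumption: 1, 5, 6, 13 and 17 are taken as catalogue chemicals; methoxyacetylene is too volatile and labile to store, so it is made immediately before use (step 10).

**Route**

Step 1
Reactants: 1 2,4-dihydroxy-5-methoxybenzaldehyde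
Product: 2 2,4-bis(benzyloxy)-5-methoxybenzaldehyde
Conditions: BnBr (2.3 equiv), K2CO3, DMF, 60 °C
Reagents that add atoms: benzyl bromide, BrCc1ccccc1
Why: Williamson etherification of both phenols with a carbonate base in a dipolar aprotic solvent is routine, the chelated ortho phenol included once the mixture is warmed.

Step 2
Reactants: 2 2,4-bis(benzyloxy)-5-methoxybenzaldehyde
Product: 3 2,4-bis(benzyloxy)-5-methoxybenzoic acid
Conditions: NaClO2, NaH2PO4, 2-methyl-2-butene (excess), t-BuOH/THF/H2O, 0 °C to rt
Reagents that add atoms: sodium chlorite NaClO2, [Na+].[O-]Cl=O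
Why: Pinnick oxidation converts aryl aldehydes to acids under buffered conditions, and the alkene scavenger removes hypochlorous acid before it can chlorinate the electron-rich ring.

Step 3
Reactants: 3 2,4-bis(benzyloxy)-5-methoxybenzoic acid
Product: 4 2,4-bis(benzyloxy)-5-methoxybenzoyl chloride
Conditions: (COCl)2 (1.2 equiv), DMF (cat.), CH2Cl2, 0 °C to rt; volatiles removed, used crude
Reagents that add atoms: oxalyl chloride, O=C(Cl)C(=O)Cl
Why: Acid chloride formation through the Vilsmeier-type chloroiminium species from oxalyl chloride and catalytic DMF is standard and leaves aryl benzyl ethers untouched at these temperatures.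

Step 4
Reactants: 5 tert-butyl acetate, 6 (benzyloxy)acetyl chloride
Product: 7 tert-butyl 4-(benzyloxy)-3-oxobutanoate
Conditions: 5 (2.2 equiv), LiN(SiMe3)2 (2.2 equiv), THF, −78 °C; then 6 (1 equiv), −78 °C; aqueous NH4Cl
Reagents that add atoms: none
Why: Crossed Claisen acylation of the lithium enolate of tert-butyl acetate by an acid chloride gives the β-keto ester, the second equivalent of enolate taking up its acidic proton so that double acylation is avoided.

Step 5
Reactants: 7 tert-butyl 4-(benzyloxy)-3-oxobutanoate
Product: 8 tert-butyl 4-(benzyloxy)-2-[(dimethylamino)methylidene]-3-oxobutanoate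
Conditions: Me2NCH(OMe)2 (1.2 equiv), toluene, rt to 50 °C
Reagents that add atoms: N,N-dimethylformamide dimethyl acetal, COC(OC)N(C)C
Why: Condensation of the active methylene of a β-keto ester with an amide acetal (enaminone formation) runs under neutral conditions and installs the one-carbon unit that becomes C2 of the pyranone.

Step 6
Reactants: 8 tert-butyl 4-(benzyloxy)-2-[(dimethylamino)methylidene]-3-oxobutanoate, 4 2,4-bis(benzyloxy)-5-methoxybenzoyl chloride
Product: 10 tert-butyl 5-(benzyloxy)-6-[2,4-bis(benzyloxy)-5-methoxyphenyl]-4-oxo-4H-pyran-3-carboxylate, via acylated enaminone 9 (not isolated)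
Conditions: LiN(SiMe3)2 (2.5 equiv) added to 8 and 4 (1.1 equiv), THF, −78 °C; then aqueous HCl, Et2O, rt
Reagents that add atoms: none
Why: The enaminone is deprotonated at its γ-methylene in the presence of the acid chloride and C-acylated (Claisen-type acylation of an enaminone anion), and acid then lets the enol oxygen of the new 1,3-diketone add to the aminomethylene carbon and expel dimethylamine, a 6-endo addition–elimination that is the established entry to 4-oxo-4H-pyran-3-carboxylates.

Step 7
Reactants: 10 tert-butyl 5-(benzyloxy)-6-[2,4-bis(benzyloxy)-5-methoxyphenyl]-4-oxo-4H-pyran-3-carboxylate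
Product: 11 5-(benzyloxy)-6-[2,4-bis(benzyloxy)-5-methoxyphenyl]-4-oxo-4H-pyran-3-carboxylic acid
Conditions: CF3CO2H/CH2Cl2 (1:4), 0 °C to rt
Reagents that add atoms: none
Why: Acidolysis of the tert-butyl ester (alkyl–oxygen cleavage with loss of isobutene) frees the acid without the hydroxide that would open the pyranone at C2, and benzyl ethers tolerate trifluoroacetic acid at this temperature.

Step 8
Reactants: 11 5-(benzyloxy)-6-[2,4-bis(benzyloxy)-5-methoxyphenyl]-4-oxo-4H-pyran-3-carboxylic acid
Product: 12 5-(benzyloxy)-6-[2,4-bis(benzyloxy)-5-methoxyphenyl]-4-oxo-4H-pyran-3-carbonyl chloride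
Conditions: (COCl)2 (1.1 equiv), DMF (cat.), CH2Cl2, 0 °C; volatiles removed, used crude
Reagents that add atoms: oxalyl chloride, O=C(Cl)C(=O)Cl
Why: The same chloroiminium-mediated acid chloride formation applies, with only a slight excess of oxalyl chloride at 0 °C so that the pyranone carbonyl is not converted into a chloropyrylium salt.

Step 9
Reactants: 13 hexacarbonylchromium Cr(CO)6, 12 5-(benzyloxy)-6-[2,4-bis(benzyloxy)-5-methoxyphenyl]-4-oxo-4H-pyran-3-carbonyl chloride
Product: 16 pentacarbonyl{[5-(benzyloxy)-6-[2,4-bis(benzyloxy)-5-methoxyphenyl]-4-oxo-4H-pyran-3-yl](methoxy)methylidene}chromium, via disodium pentacarbonylchromate 14 (not isolated), via sodium acylchromate 15 (not isolated)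
Conditions: 13, NaC10H8 (sodium naphthalenide, 2 equiv), THF, −78 to 0 °C; 12 in THF, −78 to 0 °C; THF removed; Me3OBF4 (1.1 equiv), CH2Cl2, 0 °C; chromatography under argon
Reagents that add atoms: trimethyloxonium tetrafluoroborate Me3OBF4, C[O+](C)C.F[B-](F)(F)F
Why: Acylation of the pentacarbonylchromate dianion by an acid chloride followed by O-methylation of the acylchromate with an oxonium salt is the known organolithium-free entry to alkoxycarbene complexes of zerovalent chromium, chosen because a 3-lithiated 4-pyranone would open by β-elimination of the ring oxygen.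

Step 10
Reactants: 17 2-chloro-1,1-dimethoxyethane (chloroacetaldehyde dimethyl acetal)
Product: 19 methoxyacetylene, via sodium methoxyacetylide 18 (not isolated)
Conditions: NaNH2 (3 equiv), liquid NH3, −33 °C; NH3 evaporated; saturated aqueous NH4Cl, −20 °C; low-boiling distillate collected in cold THF and used at once
Reagents that add atoms: none
Why: Twofold elimination (HCl, then methanol) from the chloroacetal with sodium amide in liquid ammonia is the classical synthesis of alkoxyacetylenes, the acetylide salt protecting the product until the cold aqueous quench.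

Step 11
Reactants: 16 pentacarbonyl{[5-(benzyloxy)-6-[2,4-bis(benzyloxy)-5-methoxyphenyl]-4-oxo-4H-pyran-3-yl](methoxy)methylidene}chromium, 19 methoxyacetylene
Product: 21 3-(benzyloxy)-2-[2,4-bis(benzyloxy)-5-methoxyphenyl]-8-hydroxy-5,7-dimethoxy-4H-chromen-4-one, via tricarbonylchromium arene complex 20 (not isolated)
Conditions: 19 (3 equiv, THF solution), THF, 50 °C, sealed vessel, argon; then air, light, CH2Cl2, rt; filtration through silica
Reagents that add atoms: none
Why: Proposed new method: the Dötz benzannulation of alkenyl- and aryl(alkoxy)carbene complexes of zerovalent chromium with alkynes is the closest known reaction type, but a 4-oxopyran-3-yl carbene combined with an alkynyl ether has not been demonstrated. Mechanistically, thermal loss of one CO from 16 lets 19 coordinate and insert into the Cr=C bond with its CH carbon bonding to the carbene carbon (C5–C6), the methoxy-bearing carbon becomes the new donor-stabilised carbene carbon, and CO insertion there gives a chromium-bound dienylketene (C7–C8). Ring A then closes by a thermal six-electron electrocyclisation of the ketene carbon onto the pyranone C2 carbon (C8–C8a), and enolisation of the resulting cyclohexadienone gives the C8 phenol as the Cr(CO)3 complex 20, from which air and light release 21. No stereocentre is created. The step needs one regiochemistry of insertion, and both the steric bias of a terminal alkyne (the CH end goes to the carbene carbon) and the oxygen lone pair that stabilises the carbene at the methoxy-bearing carbon point the same way, placing OMe at C7 next to the new C8 hydroxyl. It also needs CO insertion to outrun cyclopentannulation, which the methoxy rather than amino donor on the carbene carbon, chromium as the metal and an ether solvent at moderate temperature favour, while the pyranone offers only its C2–H carbon for ring closure.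

Step 12
Reactants: 21 3-(benzyloxy)-2-[2,4-bis(benzyloxy)-5-methoxyphenyl]-8-hydroxy-5,7-dimethoxy-4H-chromen-4-one
Product: 22 3-(benzyloxy)-2-[2,4-bis(benzyloxy)-5-methoxyphenyl]-5,7,8-trimethoxy-4H-chromen-4-one
Conditions: MeI, K2CO3, DMF, rt
Reagents that add atoms: iodomethane, CI
Why: Williamson methylation of the only free phenol should proceed normally, since the C8 hydroxyl, although flanked by O1 and the C7 methoxy, is not hydrogen-bonded to the carbonyl.

Step 13
Reactants: 22 3-(benzyloxy)-2-[2,4-bis(benzyloxy)-5-methoxyphenyl]-5,7,8-trimethoxy-4H-chromen-4-one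
Product: 23 2-(2,4-dihydroxy-5-methoxyphenyl)-3,5-dihydroxy-7,8-dimethoxy-4H-chromen-4-one
Conditions: BCl3 (excess, CH2Cl2 solution), pentamethylbenzene, CH2Cl2, −78 to 0 °C; then MeOH/H2O
Reagents that add atoms: none
Why: BCl3 cleaves aryl benzyl ethers at low temperature with pentamethylbenzene trapping the benzyl cations, and on warming to 0 °C it removes the C5 methyl ether selectively through the six-membered boron chelate with the C4 carbonyl (chelation-controlled Lewis acid dealkylation), whereas the methyl ethers at C7, C8 and C5' lack such assistance.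

**Compound list**

1 | 2,4-dihydroxy-5-methoxybenzaldehyde | COc1cc(C=O)c(O)cc1O | starting material
2 | 2,4-bis(benzyloxy)-5-methoxybenzaldehyde | COc1cc(C=O)c(OCc2ccccc2)cc1OCc1ccccc1 | intermediate
3 | 2,4-bis(benzyloxy)-5-methoxybenzoic acid | COc1cc(C(=O)O)c(OCc2ccccc2)cc1OCc1ccccc1 | intermediate
4 | 2,4-bis(benzyloxy)-5-methoxybenzoyl chloride | COc1cc(C(=O)Cl)c(OCc2ccccc2)cc1OCc1ccccc1 | intermediate
5 | tert-butyl acetate | CC(=O)OC(C)(C)C | starting material
6 | (benzyloxy)acetyl chloride | ClC(=O)COCc1ccccc1 | starting material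
7 | tert-butyl 4-(benzyloxy)-3-oxobutanoate | CC(C)(C)OC(=O)CC(=O)COCc1ccccc1 | intermediate
8 | tert-butyl 4-(benzyloxy)-2-[(dimethylamino)methylidene]-3-oxobutanoate (push–pull alkene, geometry labile and not defined) | CN(C)C=C(C(=O)OC(C)(C)C)C(=O)COCc1ccccc1 | intermediate
9 | tert-butyl 4-(benzyloxy)-5-[2,4-bis(benzyloxy)-5-methoxyphenyl]-2-[(dimethylamino)methylidene]-3,5-dioxopentanoate (formed in the flask as its lithium enolate; C4 enolised, no defined configuration) | CN(C)C=C(C(=O)OC(C)(C)C)C(=O)C(OCc1ccccc1)C(=O)c1cc(OC)c(OCc2ccccc2)cc1OCc1ccccc1 | intermediate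
10 | tert-butyl 5-(benzyloxy)-6-[2,4-bis(benzyloxy)-5-methoxyphenyl]-4-oxo-4H-pyran-3-carboxylate | CC(C)(C)OC(=O)c1coc(-c2cc(OC)c(OCc3ccccc3)cc2OCc2ccccc2)c(OCc2ccccc2)c1=O | intermediate
11 | 5-(benzyloxy)-6-[2,4-bis(benzyloxy)-5-methoxyphenyl]-4-oxo-4H-pyran-3-carboxylic acid | OC(=O)c1coc(-c2cc(OC)c(OCc3ccccc3)cc2OCc2ccccc2)c(OCc2ccccc2)c1=O | intermediate
12 | 5-(benzyloxy)-6-[2,4-bis(benzyloxy)-5-methoxyphenyl]-4-oxo-4H-pyran-3-carbonyl chloride | ClC(=O)c1coc(-c2cc(OC)c(OCc3ccccc3)cc2OCc2ccccc2)c(OCc2ccccc2)c1=O | intermediate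
13 | hexacarbonylchromium, Cr(CO)6 | O=C=[Cr](=C=O)(=C=O)(=C=O)(=C=O)=C=O | starting material
14 | disodium pentacarbonylchromate, Na2Cr(CO)5 (formed in the flask) | [Na+].[Na+].O=C=[Cr-2](=C=O)(=C=O)(=C=O)=C=O | intermediate
15 | sodium pentacarbonyl{5-(benzyloxy)-6-[2,4-bis(benzyloxy)-5-methoxyphenyl]-4-oxo-4H-pyran-3-carbonyl}chromate (formed in the flask) | [Na+].O=C(c1coc(-c2cc(OC)c(OCc3ccccc3)cc2OCc2ccccc2)c(OCc2ccccc2)c1=O)[Cr-](=C=O)(=C=O)(=C=O)(=C=O)=C=O | intermediate
16 | pentacarbonyl{[5-(benzyloxy)-6-[2,4-bis(benzyloxy)-5-methoxyphenyl]-4-oxo-4H-pyran-3-yl](methoxy)methylidene}chromium | COC(=[Cr](=C=O)(=C=O)(=C=O)(=C=O)=C=O)c1coc(-c2cc(OC)c(OCc3ccccc3)cc2OCc2ccccc2)c(OCc2ccccc2)c1=O | intermediate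
17 | 2-chloro-1,1-dimethoxyethane (chloroacetaldehyde dimethyl acetal) | COC(CCl)OC | starting material
18 | sodium methoxyacetylide (formed in the flask) | [Na+].[C-]#COC | intermediate
19 | methoxyacetylene (methoxyethyne) | COC#C | intermediate
20 | tricarbonylchromium complex of 21, Cr(CO)3 bound η6 to ring A (formed in the flask; written as the two bonded partners) | O=C=[Cr](=C=O)=C=O.O=c1c(OCc2ccccc2)c(-c2cc(OC)c(OCc3ccccc3)cc2OCc2ccccc2)oc2c(O)c(OC)cc(OC)c12 | intermediate
21 | 3-(benzyloxy)-2-[2,4-bis(benzyloxy)-5-methoxyphenyl]-8-hydroxy-5,7-dimethoxy-4H-chromen-4-one | O=c1c(OCc2ccccc2)c(-c2cc(OC)c(OCc3ccccc3)cc2OCc2ccccc2)oc2c(O)c(OC)cc(OC)c12 | intermediate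
22 | 3-(benzyloxy)-2-[2,4-bis(benzyloxy)-5-methoxyphenyl]-5,7,8-trimethoxy-4H-chromen-4-one | O=c1c(OCc2ccccc2)c(-c2cc(OC)c(OCc3ccccc3)cc2OCc2ccccc2)oc2c(OC)c(OC)cc(OC)c12 | intermediate
23 | 2-(2,4-dihydroxy-5-methoxyphenyl)-3,5-dihydroxy-7,8-dimethoxy-4H-chromen-4-one | COc1cc(-c2oc3c(OC)c(OC)cc(O)c3c(=O)c2O)c(O)cc1O | target

**Count**

Total steps: 13.
Longest linear sequence: 10 steps (1, 2, 3, 6, 7, 8, 9, 11, 12, 13).

**Steps most likely to fail**

1. Step 11. After insertion of the alkynyl ether the new oxygen-stabilised carbene may stall before CO insertion or divert to non-benzannulated products. The excess ynol ether may oligomerise, and the C4 carbonyl may intercept the vinylcarbene.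
Fallback: ring A is taken from an arene instead of being annulated; the sequence sets out from aldehyde 2 and comes back at 22. Commercial 1,2,3,5-tetramethoxybenzene is acetylated with acetyl chloride and AlCl3 (CH2Cl2, 0 °C to rt), the flanked methoxy ortho to the new ketone being cleaved in the same operation, to give 1-(2-hydroxy-3,4,6-trimethoxyphenyl)ethan-1-one F1. Claisen–Schmidt condensation of F1 with 2 (KOH, EtOH, rt) should give (2E)-3-[2,4-bis(benzyloxy)-5-methoxyphenyl]-1-(2-hydroxy-3,4,6-trimethoxyphenyl)prop-2-en-1-one F2. Oxidative cyclisation with catalytic I2 in DMSO at 120 °C gives 2-[2,4-bis(benzyloxy)-5-methoxyphenyl]-5,7,8-trimethoxy-4H-chromen-4-one F3. Epoxidation of the C2=C3 bond with dimethyldioxirane (acetone/CH2Cl2, 0 °C) and opening with a trace of TsOH gives 2-[2,4-bis(benzyloxy)-5-methoxyphenyl]-3-hydroxy-5,7,8-trimethoxy-4H-chromen-4-one F4. Benzylation (BnBr, K2CO3, DMF) then gives 22, and step 13 follows unchanged.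

2. Step 9. The oxonium salt may methylate the pyranone carbonyl oxygen in competition with the acylchromate oxygen, and the acylchromate may protonate or oxidise during the solvent exchange that the oxonium salt requires.
Fallback: the O–methyl bond is made by substitution at the carbene carbon instead of by electrophilic methylation; the sequence sets out from 15 (generated from 12 and 13 as in step 9) and comes back at 16. After removal of THF the salt is taken up in degassed water and precipitated with Me4NBr as tetramethylammonium pentacarbonyl{5-(benzyloxy)-6-[2,4-bis(benzyloxy)-5-methoxyphenyl]-4-oxo-4H-pyran-3-carbonyl}chromate F5. Acetyl bromide in CH2Cl2 at −40 °C converts it into the acetoxycarbene complex pentacarbonyl{(acetyloxy)[5-(benzyloxy)-6-[2,4-bis(benzyloxy)-5-methoxyphenyl]-4-oxo-4H-pyran-3-yl]methylidene}chromium F6. Methanol added at −40 °C exchanges acetate for methoxide by addition–elimination and gives 16. If acyl transfer from 12 to the dianion itself failed, for example through attack at C2 of the pyranone, the fallback given for step 11 would be used instead.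

3. Step 13. Dealkylation may overrun to the crowded C8 or the C7 methyl ether once the mixture is warmed for the C5 cleavage, and liberated benzyl cations may alkylate the electron-rich rings if trapping is incomplete.
Fallback: the two kinds of cleavage are separated and the benzyl groups are removed without a Lewis acid; the sequence sets out from 22 and comes back at 23. Hydrogenolysis (H2, Pd/C, EtOAc/MeOH, rt) should give 2-(2,4-dihydroxy-5-methoxyphenyl)-3-hydroxy-5,7,8-trimethoxy-4H-chromen-4-one F7. Chelation-controlled demethylation of its C5 methoxy with AlCl3 in MeCN at 50 °C, followed by dilute HCl, then gives 23.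

**Further compounds**

F1 | step 11 | 1-(2-hydroxy-3,4,6-trimethoxyphenyl)ethan-1-one | CC(=O)c1c(O)c(OC)c(OC)cc1OC
F2 | step 11 | (2E)-3-[2,4-bis(benzyloxy)-5-methoxyphenyl]-1-(2-hydroxy-3,4,6-trimethoxyphenyl)prop-2-en-1-one | COc1cc(/C=C/C(=O)c2c(O)c(OC)c(OC)cc2OC)c(OCc2ccccc2)cc1OCc1ccccc1
F3 | step 11 | 2-[2,4-bis(benzyloxy)-5-methoxyphenyl]-5,7,8-trimethoxy-4H-chromen-4-one | COc1cc(-c2cc(=O)c3c(OC)cc(OC)c(OC)c3o2)c(OCc2ccccc2)cc1OCc1ccccc1
F4 | step 11 | 2-[2,4-bis(benzyloxy)-5-methoxyphenyl]-3-hydroxy-5,7,8-trimethoxy-4H-chromen-4-one | COc1cc(-c2oc3c(OC)c(OC)cc(OC)c3c(=O)c2O)c(OCc2ccccc2)cc1OCc1ccccc1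
F5 | step 9 | tetramethylammonium pentacarbonyl{5-(benzyloxy)-6-[2,4-bis(benzyloxy)-5-methoxyphenyl]-4-oxo-4H-pyran-3-carbonyl}chromate | C[N+](C)(C)C.O=C(c1coc(-c2cc(OC)c(OCc3ccccc3)cc2OCc2ccccc2)c(OCc2ccccc2)c1=O)[Cr-](=C=O)(=C=O)(=C=O)(=C=O)=C=O
F6 | step 9 | pentacarbonyl{(acetyloxy)[5-(benzyloxy)-6-[2,4-bis(benzyloxy)-5-methoxyphenyl]-4-oxo-4H-pyran-3-yl]methylidene}chromium | CC(=O)OC(=[Cr](=C=O)(=C=O)(=C=O)(=C=O)=C=O)c1coc(-c2cc(OC)c(OCc3ccccc3)cc2OCc2ccccc2)c(OCc2ccccc2)c1=O
F7 | step 13 | 2-(2,4-dihydroxy-5-methoxyphenyl)-3-hydroxy-5,7,8-trimethoxy-4H-chromen-4-one | COc1cc(-c2oc3c(OC)c(OC)cc(OC)c3c(=O)c2O)c(O)cc1O
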